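**Retrosynthetic overview**

- Rings: ring A is the benzo ring, ring B the dioxane ring, ring C the pendant aryl group. The strategy rests on O1 of ring B, which joins the sp2 carbon C8a of ring A to the stereogenic benzylic carbon C2. Cutting C8a–O1 (an aryl C–O bond) leaves C2 and C3 in an open-chain threo-(1R,2R) bromo alcohol.
- Ring B is the only ring formed in the route. It is closed in step 8 by copper-catalysed intramolecular O-arylation, and the phenol MOM ether is cleaved afterwards.
- C2 is set by Felkin–Anh reduction of an α-aryloxy ketone, made from a lactate-derived Weinreb amide and the ring C Grignard reagent.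
- C3–O4 is made by Mitsunobu inversion of ethyl (S)-lactate with the ring A bromophenol; the bromine ortho to O4 marks the future C8a.
- The ring A phenol comes from 5-bromovanillin by Wittig ethylidenation and Z-to-E equilibration.

Key step: step 8

Remark on the chemistry: the dioxane ring is numbered O1, C2 (aryl-bearing), C3 (methyl-bearing), O4, C4a, C8a; the target is the trans-(2R,3R) isomer, which corresponds to the threo-(1R,2R) open-chain alcohol, and the three starting materials are taken as commercial.

**Route**

Step 1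
Reactants: 1 5-bromovanillin
Product: 2 (E/Z)-2-bromo-6-methoxy-4-(prop-1-enyl)phenol (mixture of alkene isomers)
Conditions: EtPPh3Br (2.5 equiv), KOtBu (3.5 equiv), THF, 0 °C → rt; aq NH4Cl
Reagents that add atoms: ethyltriphenylphosphonium bromide, CC[P+](c1ccccc1)(c1ccccc1)c1ccccc1.[Br-]
Why: Wittig olefination with the non-stabilised ethylidene ylide, used in excess because the first equivalent of base forms the phenoxide and the phenoxide-deactivated aldehyde still reacts with so reactive a ylide; a Z-rich mixture is expected and is corrected in step 2.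

Step 2
Reactants: 2 (E/Z)-2-bromo-6-methoxy-4-(prop-1-enyl)phenol
Product: 3 2-bromo-6-methoxy-4-[(E)-prop-1-enyl]phenol
Conditions: PdCl2(MeCN)2 (5 mol %), CH2Cl2, rt
Reagents that add atoms: none
Why: Divalent-palladium-catalysed alkene isomerisation equilibrates the β-methylstyrene to the conjugated, strongly favoured E isomer, and the aryl bromide is inert because no zerovalent palladium is formed.

Step 3
Reactants: 3 2-bromo-6-methoxy-4-[(E)-prop-1-enyl]phenol; 4 ethyl (S)-lactate
Product: 5 ethyl (R)-2-{2-bromo-6-methoxy-4-[(E)-prop-1-enyl]phenoxy}propanoate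
Conditions: PPh3, DIAD, THF, 0 °C → rt
Reagents that add atoms: none
Why: Mitsunobu reaction, in which the acidic ortho-bromophenol displaces the activated lactate hydroxyl by SN2 with clean inversion, turning the (S)-lactate carbon into the (R)-aryloxy carbon that becomes C3.

Step 4
Reactants: 5 ethyl (R)-2-{2-bromo-6-methoxy-4-[(E)-prop-1-enyl]phenoxy}propanoate
Product: 6 (R)-2-{2-bromo-6-methoxy-4-[(E)-prop-1-enyl]phenoxy}-N-methoxy-N-methylpropanamide
Conditions: MeNH(OMe)·HCl (1.5 equiv), iPrMgCl (3 equiv), THF, −20 °C; aq NH4Cl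
Reagents that add atoms: N,O-dimethylhydroxylamine hydrochloride, CNOC.Cl
Why: Weinreb amide formation by aminolysis of the ester with the chloromagnesium amide made in the flask, at a temperature where the α-aryloxy stereocentre is not enolised and iPrMgCl does not exchange with the electron-rich aryl bromide.

Step 5
Reactants: 7 4-bromo-2,6-dimethoxyphenol
Product: 8 5-bromo-1,3-dimethoxy-2-(methoxymethoxy)benzene
Conditions: MOMCl, iPr2NEt, CH2Cl2, 0 °C → rt
Reagents that add atoms: chloromethyl methyl ether, COCCl
Why: O-alkylation of the phenol (Williamson-type acetal formation) gives a MOM ether that tolerates the Grignard, hydride, carbonate and copper conditions that follow.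

Step 6
Reactants: 6 (R)-2-{2-bromo-6-methoxy-4-[(E)-prop-1-enyl]phenoxy}-N-methoxy-N-methylpropanamide; 8 5-bromo-1,3-dimethoxy-2-(methoxymethoxy)benzene
Product: 10 (R)-2-{2-bromo-6-methoxy-4-[(E)-prop-1-enyl]phenoxy}-1-[3,5-dimethoxy-4-(methoxymethoxy)phenyl]propan-1-one, via aryl Grignard reagent 9 (not isolated)
Conditions: 8, Mg turnings, cat. I2, THF, 50 °C; then 6, THF, 0 °C → rt; aq NH4Cl
Reagents that add atoms: none
Why: Weinreb ketone synthesis, in which the aryl Grignard adds once to give a stable magnesium chelate that releases the ketone only on quench, so over-addition and enolisation of the α-aryloxy centre are avoided and the aryl bromide of 6 does not exchange with an arylmagnesium halide.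

Step 7
Reactants: 10 (R)-2-{2-bromo-6-methoxy-4-[(E)-prop-1-enyl]phenoxy}-1-[3,5-dimethoxy-4-(methoxymethoxy)phenyl]propan-1-one
Product: 11 (1R,2R)-2-{2-bromo-6-methoxy-4-[(E)-prop-1-enyl]phenoxy}-1-[3,5-dimethoxy-4-(methoxymethoxy)phenyl]propan-1-ol
Conditions: K-Selectride, K[HB(s-Bu)3] (1.2 equiv), THF, −78 °C; then H2O
Reagents that add atoms: none
Why: Felkin–Anh-controlled hydride reduction, in which the C–OAr bond lies anti to the incoming bulky hydride, which passes the small hydrogen at the existing (R) centre and should give the threo-(1R) alcohol; the poorly donating, doubly ortho-substituted aryloxy oxygen and the potassium counter-ion disfavour the competing chelate pathway to the erythro isomer.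

Step 8
Reactants: 11 (1R,2R)-2-{2-bromo-6-methoxy-4-[(E)-prop-1-enyl]phenoxy}-1-[3,5-dimethoxy-4-(methoxymethoxy)phenyl]propan-1-ol
Product: 12 (2R,3R)-2-[3,5-dimethoxy-4-(methoxymethoxy)phenyl]-5-methoxy-3-methyl-7-[(E)-prop-1-enyl]-2,3-dihydro-1,4-benzodioxine
Conditions: CuI (10 mol %), 3,4,7,8-tetramethyl-1,10-phenanthroline (20 mol %), Cs2CO3 (2 equiv), toluene (0.03 M), 110 °C, argon
Reagents that add atoms: none
Why: Cs2CO3 generates the C2 alkoxide, which binds phenanthroline-ligated monovalent copper; the copper alkoxide activates the neighbouring C8a–Br bond (oxidative addition to a trivalent copper aryl alkoxide held in a seven-membered metallacycle) and C–O reductive elimination releases the ether, which is an intramolecular Ullmann-type etherification of a secondary alcohol with an aryl bromide, a known reaction class. Ring B (O1, C2, C3, O4, C4a, C8a) closes in a 6-exo sense by ipso substitution at C8a. No stereocentre is created and no bond at C2 or C3 is broken, so the threo-(1R,2R) alcohol maps with retention onto the trans-(2R,3R) ring. The step needs O-arylation to outrun protodebromination, intermolecular coupling and oxidation of the alkoxide to the ketone; the six-membered tether, high dilution, exclusion of oxygen and a copper alkoxide that resists β-hydride elimination secure this, and the single bromine ortho to O4 leaves no regiochemical choice on ring A. The MOM acetal, the aryl methyl ethers and the E-propenyl group are inert to carbonate and copper at this temperature.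

Step 9
Reactants: 12 (2R,3R)-2-[3,5-dimethoxy-4-(methoxymethoxy)phenyl]-5-methoxy-3-methyl-7-[(E)-prop-1-enyl]-2,3-dihydro-1,4-benzodioxine
Product: 13 4-[(2R,3R)-5-methoxy-3-methyl-7-[(E)-prop-1-enyl]-2,3-dihydro-1,4-benzodioxin-2-yl]-2,6-dimethoxyphenol
Conditions: conc. aq HCl (cat.), MeOH, rt → 40 °C
Reagents that add atoms: none
Why: Acid-catalysed transacetalisation of the phenolic MOM acetal to methanol, run dilute and near room temperature so that the benzylic C2–O1 ether and the E-propenyl group should not ionise and neither stereocentre is touched.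

**Compound list**

1 | 5-bromovanillin (3-bromo-4-hydroxy-5-methoxybenzaldehyde) | O=Cc1cc(Br)c(O)c(OC)c1 | starting material
2 | (E/Z)-2-bromo-6-methoxy-4-(prop-1-enyl)phenol (mixture of alkene isomers) | CC=Cc1cc(Br)c(O)c(OC)c1 | intermediate
3 | 2-bromo-6-methoxy-4-[(E)-prop-1-enyl]phenol | C/C=C/c1cc(Br)c(O)c(OC)c1 | intermediate
4 | ethyl (S)-lactate | C[C@H](O)C(=O)OCC | starting material
5 | ethyl (R)-2-{2-bromo-6-methoxy-4-[(E)-prop-1-enyl]phenoxy}propanoate | CCOC(=O)[C@@H](C)Oc1c(Br)cc(/C=C/C)cc1OC | intermediate
6 | (R)-2-{2-bromo-6-methoxy-4-[(E)-prop-1-enyl]phenoxy}-N-methoxy-N-methylpropanamide | CON(C)C(=O)[C@@H](C)Oc1c(Br)cc(/C=C/C)cc1OC | intermediate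
7 | 4-bromo-2,6-dimethoxyphenol | Oc1c(OC)cc(Br)cc1OC | starting material
8 | 5-bromo-1,3-dimethoxy-2-(methoxymethoxy)benzene | COCOc1c(OC)cc(Br)cc1OC | intermediate
9 | [3,5-dimethoxy-4-(methoxymethoxy)phenyl]magnesium bromide | COCOc1c(OC)cc([Mg]Br)cc1OC | intermediate (not isolated)
10 | (R)-2-{2-bromo-6-methoxy-4-[(E)-prop-1-enyl]phenoxy}-1-[3,5-dimethoxy-4-(methoxymethoxy)phenyl]propan-1-one | O=C(c1cc(OC)c(OCOC)c(OC)c1)[C@@H](C)Oc1c(Br)cc(/C=C/C)cc1OC | intermediate
11 | (1R,2R)-2-{2-bromo-6-methoxy-4-[(E)-prop-1-enyl]phenoxy}-1-[3,5-dimethoxy-4-(methoxymethoxy)phenyl]propan-1-ol | O[C@H](c1cc(OC)c(OCOC)c(OC)c1)[C@@H](C)Oc1c(Br)cc(/C=C/C)cc1OC | intermediate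
12 | (2R,3R)-2-[3,5-dimethoxy-4-(methoxymethoxy)phenyl]-5-methoxy-3-methyl-7-[(E)-prop-1-enyl]-2,3-dihydro-1,4-benzodioxine | C/C=C/c1cc(OC)c2c(c1)O[C@H](c1cc(OC)c(OCOC)c(OC)c1)[C@@H](C)O2 | intermediate
13 | 4-[(2R,3R)-5-methoxy-3-methyl-7-[(E)-prop-1-enyl]-2,3-dihydro-1,4-benzodioxin-2-yl]-2,6-dimethoxyphenol | C/C=C/c1cc(OC)c2c(c1)O[C@H](c1cc(OC)c(O)c(OC)c1)[C@@H](C)O2 | target

**Step count**

Total steps: 9. Longest linear sequence: 8 steps (steps 1, 2, 3, 4, 6, 7, 8, 9 from 5-bromovanillin); step 5 is a one-step side branch.

**Steps most likely to fail**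

Step 8. Oxidative addition at the electron-rich, ortho-alkoxy aryl bromide may be slow, so that protodebromination, intermolecular etherification or oxidation of the benzylic alkoxide competes with ring closure. The fallback sets out from 11 and closes ring B at the other bond of O1 (C2–O1), a known acid-mediated mode for this ring system. Miyaura borylation of 11 (B2pin2, Pd(dppf)Cl2, KOAc, dioxane, 90 °C) should give the pinacol boronate F1. Oxidation (NaBO3·4H2O, THF/H2O, rt) should give the phenol F2. Dilute HCl in MeOH then ionises the electron-rich benzylic alcohol; the C8a phenol captures the cation, and thermodynamic control by the fixed C3 methyl group should place the aryl group trans. The MOM group is lost in the same operation, so the sequence comes back to the route at the target 13.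

Step 7. Facial selectivity may be poor if chelate-type hydride delivery competes with the Felkin–Anh pathway, and enolisation of the α-aryloxy ketone could erode the lactate-derived centre. The fallback sets out from 10 and uses chelation deliberately. Zn(BH4)2 (Et2O, −20 °C) should give the erythro alcohol F3. Mitsunobu inversion at the benzylic carbon (4-nitrobenzoic acid, PPh3, DIAD, THF) should give the threo 4-nitrobenzoate F4. Methanolysis (K2CO3, MeOH, rt) comes back to the route at 11.

Step 1. Ylide addition to the phenoxide-deactivated aldehyde may be sluggish, and the alkene is formed Z-rich, so the step depends on the later equilibration. The fallback sets out from 1 and reverses the order of events. Mitsunobu coupling of 1 with 4 (PPh3, DIAD, THF) should give the aldehyde ester F5, in which the aldehyde is no longer deactivated. Takai–Utimoto ethylidenation (CH3CHI2, CrCl2, THF, rt) is non-basic, aldehyde-selective and E-selective. It should convert F5 into 5 without touching the α-aryloxy centre, any residual Z isomer being equilibrated with PdCl2(MeCN)2 as in step 2. The sequence comes back to the route at 5.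

**Further compounds**

F1 | step 8 | (1R,2R)-1-[3,5-dimethoxy-4-(methoxymethoxy)phenyl]-2-{2-methoxy-4-[(E)-prop-1-enyl]-6-(4,4,5,5-tetramethyl-1,3,2-dioxaborolan-2-yl)phenoxy}propan-1-ol | O[C@H](c1cc(OC)c(OCOC)c(OC)c1)[C@@H](C)Oc1c(B2OC(C)(C)C(C)(C)O2)cc(/C=C/C)cc1OC
F2 | step 8 | 2-{[(1R,2R)-1-hydroxy-1-[3,5-dimethoxy-4-(methoxymethoxy)phenyl]propan-2-yl]oxy}-3-methoxy-5-[(E)-prop-1-enyl]phenol | O[C@H](c1cc(OC)c(OCOC)c(OC)c1)[C@@H](C)Oc1c(O)cc(/C=C/C)cc1OC
F3 | step 7 | (1S,2R)-2-{2-bromo-6-methoxy-4-[(E)-prop-1-enyl]phenoxy}-1-[3,5-dimethoxy-4-(methoxymethoxy)phenyl]propan-1-ol | O[C@@H](c1cc(OC)c(OCOC)c(OC)c1)[C@@H](C)Oc1c(Br)cc(/C=C/C)cc1OC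
F4 | step 7 | (1R,2R)-2-{2-bromo-6-methoxy-4-[(E)-prop-1-enyl]phenoxy}-1-[3,5-dimethoxy-4-(methoxymethoxy)phenyl]propyl 4-nitrobenzoate | O=C(O[C@H](c1cc(OC)c(OCOC)c(OC)c1)[C@@H](C)Oc1c(Br)cc(/C=C/C)cc1OC)c1ccc([N+](=O)[O-])cc1
F5 | step 1 | ethyl (R)-2-(2-bromo-4-formyl-6-methoxyphenoxy)propanoate | CCOC(=O)[C@@H](C)Oc1c(Br)cc(C=O)cc1OC
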